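The reagent left over is the count to keep: in the proposed steps each target takes one reagent, and at 0.90 equiv reagent is the limiting reagent.

| flask | substrate | reagent | free catalyst | second catalyst | temperature | remark | time |
|---|---|---|---|---|---|---|---|
| east | 0.037 M | 0.90 equiv | 3.5 mol% | 0.1 mol% | 50 °C | run made earlier |  |
| south-east | 0.037 M | 0.90 equiv | 5.5 mol% | 0.1 mol% | 80 °C | run made earlier |  |
| north-west | 0.074 M | 0.90 equiv | 2.5 mol% | 0.1 mol% | 50 °C | run made earlier |  |
| summer | 0.037 M | 0.900 equiv | 2.5 mol% | 0.1 mol% | 55 °C |  | 4.0 h |
| dawn | 0.037 M | 0.900 equiv | 2.5 mol% | 0.1 mol% | 105 °C |  | 4.0 h |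
| spring | 0.037 M | 0.900 equiv | 2.5 mol% | 0.1 mol% | 80 °C |  | 4.0 h |

east run (percent of the substrate charged)

| time / h | target / % | substrate / % |
|---|---|---|
| 0.500 | 0 | 8.6 |
| 1.00 | 0.5 | 2.6 |
| 1.50 | 4.6 | 2.3 |
| 2.00 | 3.7 | 2.6 |
| 2.50 | 4.9 | 1.2 |
| 3.00 | 6.0 | 1.1 |

south-east run (percent of the substrate charged)

| time / min | target / % | substrate / % |
|---|---|---|
| 4.00 | 0.1 | 10.9 |
| 8.00 | 1.4 | 9.5 |
| 12.0 | 1.1 | 9.9 |
| 25.0 | 3.5 | 8.9 |
| 40.0 | 4.2 | 9.0 |
| 50.0 | 6.2 | 10.7 |

north-west run (percent of the substrate charged)

| time / h | target / % | substrate / % |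
|---|---|---|
| 0.250 | 3.5 | 16.1 |
| 0.500 | 2.3 | 4.2 |
| 0.833 | 5.1 | 2.8 |
| 1.50 | 6.1 | 2.3 |
| 3.00 | 10.5 | 1.8 |

(scatter of a reading: 1 percentage point)

- percentages count the substrate that a species holds: one self-condensation product counts as two
- steps that have been proposed: second catalyst + open intermediate <-> catalyst intermediate; second catalyst + target -> spent catalyst; reagent + catalyst intermediate -> second catalyst + target; 2 substrate -> self-condensation product; substrate + free catalyst <-> free catalyst + open intermediate

- the best flask by amount of target, in percent of the substrate charged; "all alike" if 1.5 percentage points covers them all (summer / dawn / spring / all alike)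
- amount of target at the end, in percent of the substrate charged, summer
- amount of target at the end, in percent of the substrate charged, dawn
- amount of target at the end, in percent of the substrate charged, spring

Two times matter. One is the asked 4.0 h. The other comes from the south-east run, the earlier run at the temperature of spring, where target reads 6.2% at 50.0 min, a climb read at 0.0744 h⁻¹ in fractions of the substrate charge, with the scatter of that reading in it. The charged reagent over that climb, the time the reagent lasts at a steady rate, is the reagent time 12.1 h.

The exchange of substrate with open intermediate adds no third time. In the south-east run substrate reads 10.9% at 4.00 min and 10.7% at 50.0 min, so that exchange reaches its level far sooner than the reagent time. Spring has less free catalyst, 2.5 mol% against 5.5 mol%, but that first reading time, stretched in proportion in this reckoning, stands far below the reagent time.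

The asked time is about a third of the reagent time. By the fraction left, this reckoning gives spring 66.9% of its reagent and 29.8% target, taking the climb as steady and as the same at the lower free catalyst of spring. This reckoning gives no number for dawn, which is hotter than any earlier run.

The forecast names dawn as best, with 9% for summer, 34% for dawn and 21% for spring, the last lower than the reckoning above. In its words: “Neither loss is measured, so I discount the higher figures, especially dawn.”

    second catalyst + open intermediate ⇌ catalyst intermediate (K = 330 M⁻¹, k = 12000 M⁻¹ min⁻¹, Ea = 44.0 kJ mol⁻¹, ΔH = −64.0 kJ mol⁻¹)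
    second catalyst + target → spent catalyst (k = 2.20 M⁻¹ min⁻¹, Ea = 71.0 kJ mol⁻¹)
    reagent + catalyst intermediate → second catalyst + target (k = 41.0 M⁻¹ min⁻¹, Ea = 43.0 kJ mol⁻¹)
    2 substrate → self-condensation product (k = 6.40 × 10⁻⁴ M⁻¹ min⁻¹, Ea = 81.0 kJ mol⁻¹)
    substrate + free catalyst ⇌ free catalyst + open intermediate (K = 8.90, k = 560 M⁻¹ min⁻¹, Ea = 66.0 kJ mol⁻¹, ΔH = −49.0 kJ mol⁻¹)
    (constants at 80 °C)

Spring gives the most target, 23.4%, against 9.89% in summer and 17.0% in dawn. Dawn holds 99.0% of its second catalyst as spent catalyst at 4.00 h, and its target still reads 17.1% at 40.0 h. Spring ends with 74% of its reagent against the 66.9% reckoned. For 1.0 h the reagent time gives 91.7% left, and spring stopped at that time keeps 92%.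

The readings were computed with made-up constants; noise was put on by code.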